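## Retrosynthetic overview

1. The target is methyl shikimate carrying three different esters. The O4‑propanoyl goes on last (chemical), the O3‑acetyl comes from a lipase‑catalysed regioselective acetylation of the 3,4‑diol, and the O5‑(R)‑2‑methylbutanoyl is installed on the 3,4‑acetonide, where O5 is the only free OH.
2. The shikimate 3,4‑cis‑diol comes from anti‑selective OsO4 dihydroxylation of a 5‑silyloxy‑cyclohexa‑1,3‑diene ester, itself from E1cB opening of a 7‑oxanorbornene ester.
3. The 7‑oxanorbornene comes from a Cu(II)–bis(oxazoline)‑catalysed asymmetric Diels–Alder reaction of furan with an achiral acrylimide (first stereocentres).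
4. (R)‑2‑Methylbutanoic acid comes from Ru–H8‑BINAP asymmetric hydrogenation of tiglic acid.
5. Ring order: the oxanorbornene (six‑membered carbocycle and oxa‑bridge together) is formed first, the bridge is opened to the cyclohexadiene, and a temporary dioxolane (acetonide) is put on and taken off; no other ring is built.

Assumption: 3‑acryloyl‑1,3‑oxazolidin‑2‑one is bought as a catalogue compound; "shikimate" in trivial names means the natural 3,4‑cis/4,5‑trans configuration of the target.

## Route

Step 1
Reactants: 1 furan; 2 3‑acryloyl‑1,3‑oxazolidin‑2‑one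
Product: 3 3‑[(1R,2R,4R)‑7‑oxabicyclo[2.2.1]hept‑5‑ene‑2‑carbonyl]‑1,3‑oxazolidin‑2‑one (endo)
Conditions: [Cu((R,R)‑t‑Bu‑box)](SbF6)2 (5 mol%), furan (10 equiv), CH2Cl2, −78 °C, 40 h; recrystallise (EtOAc/hexanes) to remove the exo isomer
Reagents that add atoms: none
Why: Catalytic asymmetric Diels–Alder reaction in which the imide chelates square‑planar Cu(II) in the s‑cis form, the tert‑butyl groups of the (R,R)‑ligand block one acrylate face and furan adds endo to the other, setting C1, C2 and C4, while −78 °C suppresses the retro‑Diels–Alder equilibration that would erode ee.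

Step 2
Reactants: 3 3‑[(1R,2R,4R)‑7‑oxabicyclo[2.2.1]hept‑5‑ene‑2‑carbonyl]‑1,3‑oxazolidin‑2‑one
Product: 4 methyl (1R,2R,4R)‑7‑oxabicyclo[2.2.1]hept‑5‑ene‑2‑carboxylate
Conditions: MeMgBr (1.5 equiv) in MeOH/CH2Cl2 (gives MeOMgBr), 0 °C, 30 min; pH 7 aqueous work‑up
Reagents that add atoms: methanol CO
Why: Chelation‑assisted transesterification of the N‑acyl oxazolidinone, in which Mg binds both imide carbonyls and methoxide attacks the exocyclic C=O, so no ring stereocentre is touched (C2 becomes sp2 in step 3 anyway).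

Step 3
Reactants: 4 methyl (1R,2R,4R)‑7‑oxabicyclo[2.2.1]hept‑5‑ene‑2‑carboxylate
Product: 7 methyl (5R)‑5‑hydroxycyclohexa‑1,3‑diene‑1‑carboxylate, via lithium ester enolate 5 (not isolated), via lithium dienyl alkoxide 6 (not isolated)
Conditions: LiHMDS (1.2 equiv), THF, −78 → 0 °C, 1 h; AcOH (1.3 equiv) at −78 °C; cold work‑up, use at once
Reagents that add atoms: none
Why: E1cB β‑elimination in which the ester enolate expels the bridging oxygen from C1 and opens the oxa‑bridge to the conjugated dienoate, while the untouched C4–O stereocentre of the bicycle becomes C5 (R) of the dienol.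

Step 4
Reactants: 7 methyl (5R)‑5‑hydroxycyclohexa‑1,3‑diene‑1‑carboxylate
Product: 8 methyl (5R)‑5‑[(tert‑butyldimethylsilyl)oxy]cyclohexa‑1,3‑diene‑1‑carboxylate
Conditions: TBSCl (1.2 equiv), imidazole (2.5 equiv), CH2Cl2, 0 °C → rt
Reagents that add atoms: tert‑butyldimethylsilyl chloride CC(C)(C)[Si](C)(C)Cl
Why: Standard silylation of a secondary alcohol under mild, non‑acidic conditions, which blocks dehydration to methyl benzoate and provides the bulky allylic group that steers step 5.

Step 5
Reactants: 8 methyl (5R)‑5‑[(tert‑butyldimethylsilyl)oxy]cyclohexa‑1,3‑diene‑1‑carboxylate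
Product: 10 methyl 5‑O‑(tert‑butyldimethylsilyl)shikimate, via cyclic osmate ester 9 (not isolated)
Conditions: OsO4 (2 mol%), NMO (1.3 equiv), acetone/H2O (8:1), 0 °C → rt
Reagents that add atoms: osmium tetroxide O=[Os](=O)(=O)=O; N‑methylmorpholine N‑oxide C[N+]1([O-])CCOCC1; water O
Why: Upjohn cis‑dihydroxylation in which OsO4 adds suprafacially to the electron‑richer C3=C4 bond (C1=C2 is deactivated by the ester) on the face anti to the allylic OTBS group, giving the 3,4‑cis/4,5‑trans shikimate arrangement.

Step 6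
Reactants: 10 methyl 5‑O‑(tert‑butyldimethylsilyl)shikimate
Product: 11 methyl 3,4‑O‑isopropylidene‑5‑O‑(tert‑butyldimethylsilyl)shikimate
Conditions: 2,2‑dimethoxypropane (3 equiv), PPTS (5 mol%), CH2Cl2, rt
Reagents that add atoms: 2,2‑dimethoxypropane COC(C)(C)OC
Why: Acid‑catalysed transacetalisation that closes the five‑membered dioxolane on the cis‑3,4‑diol, with the secondary TBS ether stable to PPTS under anhydrous conditions.

Step 7
Reactants: 11 methyl 3,4‑O‑isopropylidene‑5‑O‑(tert‑butyldimethylsilyl)shikimate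
Product: 12 methyl 3,4‑O‑isopropylideneshikimate
Conditions: TBAF (1.2 equiv), AcOH (1.2 equiv), THF, 0 °C → rt
Reagents that add atoms: none
Why: Fluoride‑mediated desilylation driven by Si–F bond formation, buffered with acetic acid so that the methyl ester and acetonide are untouched and only O5 is freed.

Step 8
Reactants: 13 tiglic acid
Product: 14 (2R)‑2‑methylbutanoic acid
Conditions: H2 (2–4 atm), Ru(OAc)2[(R)‑H8‑BINAP] (0.5 mol%), MeOH, 20 °C; bulb‑to‑bulb distillation
Reagents that add atoms: none
Why: Noyori‑type asymmetric hydrogenation of an α,β‑unsaturated carboxylic acid in which the Ru‑bound carboxylate directs H2 to one enantioface of the alkene, the (R)‑ligand giving the levorotatory (R)‑acid in about 95–97% ee (check by rotation or chiral GC).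

Step 9
Reactants: 12 methyl 3,4‑O‑isopropylideneshikimate; 14 (2R)‑2‑methylbutanoic acid
Product: 16 methyl 3,4‑O‑isopropylidene‑5‑O‑[(2R)‑2‑methylbutanoyl]shikimate, via O‑acylisourea 15 (not isolated)
Conditions: DCC (1.2 equiv), DMAP (0.1 equiv), CH2Cl2, 0 °C → rt
Reagents that add atoms: none
Why: Steglich esterification in which DCC activates the acid and DMAP relays the acyl group to the only free hydroxyl (O5), while the alkyl‑only α‑stereocentre does not epimerise at 0 °C to rt.

Step 10
Reactants: 16 methyl 3,4‑O‑isopropylidene‑5‑O‑[(2R)‑2‑methylbutanoyl]shikimate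
Product: 17 methyl 5‑O‑[(2R)‑2‑methylbutanoyl]shikimate
Conditions: 80% aq. AcOH, 50 °C (or TFA/H2O 9:1, 0 °C)
Reagents that add atoms: none
Why: Acid‑catalysed acetal hydrolysis that frees the 3,4‑diol, with the esters stable to dilute acid and no base present to trigger acyl migration of the hindered O5 ester.

Step 11
Reactants: 17 methyl 5‑O‑[(2R)‑2‑methylbutanoyl]shikimate
Product: 18 methyl 3‑O‑acetyl‑5‑O‑[(2R)‑2‑methylbutanoyl]shikimate
Conditions: lipase (immobilised Burkholderia cepacia lipase, Amano PS‑IM), vinyl acetate (5 equiv), MTBE, 35 °C; stop at complete mono‑acetylation (HPLC)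
Reagents that add atoms: vinyl acetate C=COC(C)=O
Why: Lipase‑catalysed irreversible transesterification (serine‑hydrolase acyl‑enzyme, with vinyl alcohol leaving as acetaldehyde) that should acetylate only the allylic 3‑OH, whose unbranched vinylic neighbour fits the enzyme's medium pocket, whereas the 4‑OH sits between two branched oxygenated carbons, under neutral conditions that exclude acyl migration.

Step 12
Reactants: 18 methyl 3‑O‑acetyl‑5‑O‑[(2R)‑2‑methylbutanoyl]shikimate
Product: 19 methyl 3‑O‑acetyl‑4‑O‑propanoyl‑5‑O‑[(2R)‑2‑methylbutanoyl]shikimate (CNP0403577.1)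
Conditions: (EtCO)2O (3 equiv), DMAP (0.1 equiv), pyridine, CH2Cl2, 0 °C, short reaction time
Reagents that add atoms: propionic anhydride CCC(=O)OC(=O)CC
Why: DMAP‑catalysed acylation of the remaining equatorial 4‑OH, fast enough at 0 °C with excess anhydride to outrun base‑mediated O3→O4 acetyl migration, with no stereocentre affected.

## Compound list

1 | furan | c1ccoc1 | starting material
2 | 3‑acryloyl‑1,3‑oxazolidin‑2‑one | C=CC(=O)N1CCOC1=O | starting material
3 | 3‑[(1R,2R,4R)‑7‑oxabicyclo[2.2.1]hept‑5‑ene‑2‑carbonyl]‑1,3‑oxazolidin‑2‑one (endo) | O=C(N1CCOC1=O)[C@@H]1C[C@@H]2C=C[C@H]1O2 | intermediate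
4 | methyl (1R,2R,4R)‑7‑oxabicyclo[2.2.1]hept‑5‑ene‑2‑carboxylate | COC(=O)[C@@H]1C[C@@H]2C=C[C@H]1O2 | intermediate
5 | lithium ester enolate of 4 (1R,4R) | COC(O[Li])=C1C[C@@H]2C=C[C@H]1O2 | intermediate (not isolated)
6 | lithium dienyl alkoxide (lithium salt of 7) | COC(=O)C1=CC=C[C@H](O[Li])C1 | intermediate (not isolated)
7 | methyl (5R)‑5‑hydroxycyclohexa‑1,3‑diene‑1‑carboxylate | COC(=O)C1=CC=C[C@H](O)C1 | intermediate
8 | methyl (5R)‑5‑[(tert‑butyldimethylsilyl)oxy]cyclohexa‑1,3‑diene‑1‑carboxylate | COC(=O)C1=CC=C[C@H](O[Si](C)(C)C(C)(C)C)C1 | intermediate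
9 | cyclic O3,O4‑osmate(VI) ester of 10 | COC(=O)C1=C[C@H]2O[Os](=O)(=O)O[C@H]2[C@H](O[Si](C)(C)C(C)(C)C)C1 | intermediate (not isolated)
10 | methyl 5‑O‑(tert‑butyldimethylsilyl)shikimate; methyl (3R,4R,5R)‑5‑[(tert‑butyldimethylsilyl)oxy]‑3,4‑dihydroxycyclohex‑1‑ene‑1‑carboxylate | COC(=O)C1=C[C@@H](O)[C@@H](O)[C@H](O[Si](C)(C)C(C)(C)C)C1 | intermediate
11 | methyl 3,4‑O‑isopropylidene‑5‑O‑(tert‑butyldimethylsilyl)shikimate | COC(=O)C1=C[C@H]2OC(C)(C)O[C@H]2[C@H](O[Si](C)(C)C(C)(C)C)C1 | intermediate
12 | methyl 3,4‑O‑isopropylideneshikimate | COC(=O)C1=C[C@H]2OC(C)(C)O[C@H]2[C@H](O)C1 | intermediate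
13 | tiglic acid, (E)‑2‑methylbut‑2‑enoic acid | C/C=C(\C)C(=O)O | starting material
14 | (2R)‑2‑methylbutanoic acid | CC[C@@H](C)C(=O)O | intermediate
15 | O‑[(2R)‑2‑methylbutanoyl]‑N,N'‑dicyclohexylisourea | CC[C@@H](C)C(=O)OC(=NC1CCCCC1)NC1CCCCC1 | intermediate (not isolated)
16 | methyl 3,4‑O‑isopropylidene‑5‑O‑[(2R)‑2‑methylbutanoyl]shikimate | COC(=O)C1=C[C@H]2OC(C)(C)O[C@H]2[C@H](OC(=O)[C@H](C)CC)C1 | intermediate
17 | methyl 5‑O‑[(2R)‑2‑methylbutanoyl]shikimate; methyl (3R,4R,5R)‑3,4‑dihydroxy‑5‑{[(2R)‑2‑methylbutanoyl]oxy}cyclohex‑1‑ene‑1‑carboxylate | COC(=O)C1=C[C@@H](O)[C@@H](O)[C@H](OC(=O)[C@H](C)CC)C1 | intermediate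
18 | methyl 3‑O‑acetyl‑5‑O‑[(2R)‑2‑methylbutanoyl]shikimate; methyl (3R,4S,5R)‑3‑acetoxy‑4‑hydroxy‑5‑{[(2R)‑2‑methylbutanoyl]oxy}cyclohex‑1‑ene‑1‑carboxylate | COC(=O)C1=C[C@@H](OC(C)=O)[C@@H](O)[C@H](OC(=O)[C@H](C)CC)C1 | intermediate
19 | methyl (3R,4S,5R)‑3‑(acetyloxy)‑5‑{[(2R)‑2‑methylbutanoyl]oxy}‑4‑(propanoyloxy)cyclohex‑1‑ene‑1‑carboxylate | CCC(=O)O[C@@H]1[C@H](OC(C)=O)C=C(C(=O)OC)C[C@H]1OC(=O)[C@H](C)CC | target

The C4 descriptor in 10 and 17 is R only because the CIP priorities change with the O‑substituents; the spatial arrangement is that of the target throughout.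

## Step count and risks

Total steps: 12. Longest linear sequence: 11 (steps 1–7 and 9–12; step 8 is a one‑step branch).

Steps most likely to fail:

Step 11 is the least certain, because the preference of the lipase for O3 over O4 rests on a steric argument and not on a tested case. If the enzyme gives mixtures or is too slow, the fallback sets out from 17 and replaces enzymatic recognition by stereoelectronic control. Trimethyl orthoacetate with catalytic CSA in CH2Cl2 at rt converts the cis‑diol into the cyclic orthoacetate methyl 3,4‑O‑(1‑methoxyethylidene)‑5‑O‑[(2R)‑2‑methylbutanoyl]shikimate F2. Brief treatment with 80% aqueous acetic acid at rt then opens the orthoester, with the acetate ending on the pseudoaxial O3 and the equatorial 4‑OH free. The route is rejoined at 18.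

Step 12 may scramble the ester pattern if the cis‑acetate migrates from O3 to O4 under the basic acylation conditions before the hindered 4‑OH is acylated. The fallback sets out from 18 and carries out the last acyl transfer biocatalytically instead of with base: Candida antarctica lipase A, a lipase that accepts hindered secondary alcohols, with vinyl propionate in MTBE at 40 °C. The neutral medium gives no alkoxide and hence no migration. The route is rejoined at 19 and no new compound is made (entry F0).

Step 2 may suffer from retro‑Diels–Alder leakage or from attack at the ring carbonyl of the oxazolidinone. The fallback sets out from 3 and replaces the direct transesterification by hydrolysis and then O‑alkylation. LiOH/H2O2 in THF/H2O at 0 °C (Na2SO3 quench) cleaves only the exocyclic acyl group and gives (1R,2R,4R)‑7‑oxabicyclo[2.2.1]hept‑5‑ene‑2‑carboxylic acid F1. Trimethylsilyldiazomethane in MeOH/toluene at 0 °C then methylates the acid under neutral conditions. The route is rejoined at 4.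

Further compounds
F1 | step 2 | (1R,2R,4R)‑7‑oxabicyclo[2.2.1]hept‑5‑ene‑2‑carboxylic acid | OC(=O)[C@@H]1C[C@@H]2C=C[C@H]1O2
F2 | step 11 | methyl 3,4‑O‑(1‑methoxyethylidene)‑5‑O‑[(2R)‑2‑methylbutanoyl]shikimate | COC(=O)C1=C[C@H]2OC(C)(OC)O[C@H]2[C@H](OC(=O)[C@H](C)CC)C1
F0 | step 12 | none | none
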